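## Retrosynthetic overview
1. Ten-membered ring, closed last: ring-closing metathesis at C5=C6 between a C5 isopropenyl group and a C6 vinyl group.
2. γ-Lactone, second ring: the C8–C17 bond comes from an intramolecular Reformatsky reaction of a C7 2-bromopropanoate onto a C8 ketone. The C11 hydroxyl comes from enolate oxidation.
3. Key bond C7–C8: acrolein is used with inverted polarity, as a 1-acyloxyallylindium made from a 3-bromopropenyl ester, and adds to the C8 aldehyde. Two former aldehyde carbons are joined, and one reagent brings C6, C7 and C17–C19.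
4. Ring A, first ring: Diels–Alder reaction of an E γ-acetoxy enone (C1=C10) with a 1-amino-3-siloxydiene. C2 is set by CBS reduction.
5. Dienophile: Wittig reaction of a chain-extended acyl ylide with (R)-2-acetoxy-3,3-dimethoxypropanal (C8–C10). C9 comes from a lipase resolution.

Assumption: labels follow briarane numbering (C1 quaternary ring-fusion carbon, C2 propanoate carbon, C5=C6 alkene, C7 lactone O–CH, C8 tertiary carbinol, C9 acetate carbon, C10 ring-fusion CH, C11 carbinol, C12 ketone, C13=C14 enone, C15/C16/C18/C20 methyls on C1/C5/C17/C11, C19 lactone C=O); the target is 1S,2R,5Z,7S,8S,9R,10S,11S,17R; β is the ring A face that carries C15.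

## Route

Step 1
Reactants: 1 2,2-dimethoxyacetaldehyde; 2 vinylmagnesium bromide
Product: 3 rac-1,1-dimethoxybut-3-en-2-ol
Conditions: anhydrous 1 (aqueous solution dried azeotropically), THF, −78 °C → 0 °C; H2O work-up
Reagents that add atoms: none
Why: Grignard 1,2-addition to a non-enolisable aldehyde gives the racemic allylic alcohol whose carbinol carbon becomes C9 and is resolved in step 2.

Step 2
Reactants: 3 rac-1,1-dimethoxybut-3-en-2-ol
Product: 4 (R)-1,1-dimethoxybut-3-en-2-yl acetate
Conditions: immobilised Candida antarctica lipase B, vinyl acetate, MTBE, 30 °C, stopped at about 50 % conversion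
Reagents that add atoms: vinyl acetate C=COC(C)=O
Why: Lipase-catalysed kinetic resolution by irreversible transesterification follows the Kazlauskas rule (vinyl medium, dimethoxymethyl large), so only the R alcohol is acylated and C9 is fixed already carrying its final acetate.

Step 3
Reactants: 4 (R)-1,1-dimethoxybut-3-en-2-yl acetate
Product: 6 (R)-1,1-dimethoxy-3-oxopropan-2-yl acetate, via secondary ozonide 5 (not isolated)
Conditions: O3, CH2Cl2, −78 °C; Me2S, −78 °C → rt
Reagents that add atoms: ozone [O-][O+]=O
Why: Ozonolysis with reductive work-up cleaves the only alkene to the C10 aldehyde under neutral conditions that leave the α-acetoxy stereocentre C9 untouched.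

Step 4
Reactants: 7 3-chlorobutan-2-one; 8 triphenylphosphine
Product: 10 3-(triphenyl-λ5-phosphanylidene)butan-2-one, via phosphonium chloride 9 (not isolated)
Conditions: toluene, reflux; then aq NaOH, CH2Cl2, rt
Reagents that add atoms: none
Why: SN2 quaternisation of the phosphine followed by deprotonation gives the stabilised acyl ylide (standard Wittig reagent preparation, no stereocentre).

Step 5
Reactants: 10 3-(triphenyl-λ5-phosphanylidene)butan-2-one; 11 3-bromo-2-methylprop-1-ene
Product: 13 6-methyl-2-(triphenyl-λ5-phosphanylidene)hept-6-en-3-one, via lithiated ylide 12 (not isolated)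
Conditions: n-BuLi, THF, −78 °C; then 11, −78 °C → rt
Reagents that add atoms: none
Why: γ-Deprotonation of the β-keto ylide gives an ylide anion that is alkylated at its terminal carbon by the allylic bromide (ylide-anion alkylation), which turns the acetyl methyl into C3 and adds C4, C5, C16 and the metathesis handle.

Step 6
Reactants: 6 (R)-1,1-dimethoxy-3-oxopropan-2-yl acetate; 13 6-methyl-2-(triphenyl-λ5-phosphanylidene)hept-6-en-3-one
Product: 14 (2R,3E)-1,1-dimethoxy-4,8-dimethyl-5-oxonona-3,8-dien-2-yl acetate
Conditions: CH2Cl2, 40 °C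
Reagents that add atoms: none
Why: Wittig olefination with a stabilised α-methyl ylide is E-selective and neutral, so the C1=C10 alkene forms with C2 and C9 trans and C9 is not epimerised.

Step 7
Reactants: 15 butan-2-one; 16 N,N-dimethylformamide dimethyl acetal
Product: 17 (E)-1-(dimethylamino)pent-1-en-3-one
Conditions: neat, reflux, MeOH distilled off; fractional distillation
Reagents that add atoms: none
Why: Condensation of the amide acetal at the less hindered methyl group of the methyl ketone gives the E vinylogous amide (enaminone formation).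

Step 8
Reactants: 17 (E)-1-(dimethylamino)pent-1-en-3-one
Product: 19 (1E,3Z)-3-(tert-butyldimethylsilyloxy)-N,N-dimethylpenta-1,3-dien-1-amine, via potassium dienolate 18 (not isolated)
Conditions: KN(SiMe3)2, THF, −78 °C; TBSCl, −78 °C → rt
Reagents that add atoms: tert-butyldimethylsilyl chloride CC(C)(C)[Si](C)(C)Cl
Why: Kinetic deprotonation of the ethyl side gives the Z(O) enolate, and O-silylation delivers the very nucleophilic 1-amino-3-siloxydiene with its terminal methyl group pointing outward.

Step 9
Reactants: 14 (2R,3E)-1,1-dimethoxy-4,8-dimethyl-5-oxonona-3,8-dien-2-yl acetate; 19 (1E,3Z)-3-(tert-butyldimethylsilyloxy)-N,N-dimethylpenta-1,3-dien-1-amine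
Product: 20 ring A cycloadduct ketone (1R;10S;9R; C11-Me α; C14-NMe2 α; C12 OTBS enol ether)
Conditions: 19 (2 equiv), toluene, 80 °C, sealed tube
Reagents that add atoms: none
Why: In this normal-electron-demand Diels–Alder reaction the methyl-bearing nucleophilic diene terminus bonds to C10 (β to the C2 ketone), the E geometry is transferred stereospecifically into the trans C2/C9 relationship at C1 and C10, and A(1,3) strain with the C1 methyl holds H9 in the alkene plane so that the diene adds anti to the branched dimethoxymethyl group, giving 1R,10S from 9R (C11 and C14 follow the endo rule and are reset or lost later).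

Step 10
Reactants: 20 ring A cycloadduct ketone
Product: 21 ring A C2 alcohol (2R)
Conditions: (S)-Me-CBS oxazaborolidine (0.5 equiv), catecholborane (3 equiv), toluene, −78 °C → −40 °C; H2O work-up
Reagents that add atoms: none
Why: In the Corey–Bakshi–Shibata reduction the S catalyst distinguishes the quaternary C1 side from the CH2 side of the only ketone (C12 is masked as its enol ether) and delivers hydride to give the 2R alcohol, while catecholborane leaves the alkenes alone at this temperature.

Step 11
Reactants: 21 ring A C2 alcohol (2R)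
Product: 22 ring A C2 propanoate
Conditions: (EtCO)2O, Et3N, DMAP, CH2Cl2, rt
Reagents that add atoms: propanoic anhydride CCC(=O)OC(=O)CC
Why: DMAP-catalysed acylation of the only hydroxyl group installs the final C2 ester with retention.

Step 12
Reactants: 22 ring A C2 propanoate
Product: 23 enone aldehyde (C13=C14 enone; C8 aldehyde; C11-Me α)
Conditions: TFA/H2O (9:1), CH2Cl2, 0 °C → rt
Reagents that add atoms: water O
Why: Aqueous acid hydrolyses the silyl enol ether, the resulting β-amino ketone loses dimethylamine (E1cB-type elimination) to give the enone, and the same medium unmasks the acetal to the C8 aldehyde, with C11 settling as the equatorial methyl epimer.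

Step 13
Reactants: 24 acrolein; 25 2-bromopropanoyl bromide
Product: 26 3-bromoprop-1-enyl 2-bromopropanoate (E/Z mixture)
Conditions: ZnCl2 (2 mol%), CH2Cl2, −20 °C → 0 °C
Reagents that add atoms: none
Why: Lewis acid catalysed 1,4-addition of the acyl bromide to acrolein (acyl on oxygen, bromide on the terminal carbon) gives the 3-bromopropenyl ester, and both alkene isomers converge on the same allylmetal.

Step 14
Reactants: 23 enone aldehyde; 26 3-bromoprop-1-enyl 2-bromopropanoate
Product: 28 C8 carbinol (7S; 7,8-anti; 8,9-anti; C7 2-bromopropanoate; C6 vinyl), via allylindium reagent 27 (not isolated)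
Conditions: In powder (1.5 equiv), 26 (1.5 equiv), THF, 0 °C → rt; H2O work-up
Reagents that add atoms: none
Why: Proposed new method: indium metal inserts into the allylic C–Br bond of 26 much faster than into the α-bromo ester and gives a γ-acyloxyallylindium in which the former carbonyl carbon of acrolein is nucleophilic (an α-oxyallyl anion, d1 synthon); this carbon attacks the C8 aldehyde through a chair transition state, so two carbons that are both electrophilic as aldehydes are joined; the E-configured reagent gives the 7,8-anti relationship and polar Felkin–Anh control by the C9 acetate gives the 8,9-anti relationship (together 7S, with C8 erased in step 15), while enone and esters are left alone; the closest known reaction type is the Barbier-type α-hydroxyallylation of aldehydes with 3-bromopropenyl acetate or benzoate under indium, zinc or chromium mediation, and the new element is the 2-bromopropanoyl group carried along as the later Reformatsky donor.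

Step 15
Reactants: 28 C8 carbinol
Product: 29 C8 ketone (7S;9R)
Conditions: Dess–Martin periodinane, CH2Cl2, 0 °C, used at once
Reagents that add atoms: none
Why: Dess–Martin oxidation of the only secondary alcohol works without base, so the acidic C7 and C9 stereocentres flanking the new ketone and the β,γ-alkene stay in place.

Step 16
Reactants: 29 C8 ketone
Product: 31 lactone diene (7S;8S;17R; 11-deoxy), via zinc enolate 30 (not isolated)
Conditions: activated Zn dust, THF, 0 °C → rt; H2O work-up
Reagents that add atoms: none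
Why: In this intramolecular Reformatsky reaction zinc inserts into the C–Br bond and the ester enolate, tethered through O7, closes the five-membered ring on the C8 ketone with the bulky C9 substituent trans to the C7 vinyl group and the C17 methyl turned away from C9 (cis to the new OH), which sets 8S and 17R from 7S.

Step 17
Reactants: 31 lactone diene
Product: 33 seco diene (all eight stereocentres in place), via dilithium dienolate 32 (not isolated)
Conditions: LiN(SiMe3)2 (2.1 equiv), THF, −78 °C; 3-phenyl-2-(phenylsulfonyl)oxaziridine, −78 °C; H2O work-up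
Reagents that add atoms: 3-phenyl-2-(phenylsulfonyl)oxaziridine O=S(=O)(c1ccccc1)N1OC1c1ccccc1
Why: After the C8 hydroxyl is deprotonated, kinetic α′-deprotonation of the enone gives the cross-conjugated dienolate, and the Davis oxaziridine transfers oxygen to C11 from the α face, opposite the axial C1 methyl and the C10 side chain, giving the 11S tertiary alcohol (enolate hydroxylation).

Step 18
Reactants: 33 seco diene
Product: 34 CNP0240018.1 (target)
Conditions: second-generation Grubbs catalyst (15 mol%), 1,4-benzoquinone (30 mol%), toluene, 0.5 mM, 90 °C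
Reagents that add atoms: none
Why: Ring-closing metathesis at high dilution joins the 1,1-disubstituted and the monosubstituted alkene with loss of ethene, and the ring strain of the ten-membered ring strongly favours the Z trisubstituted alkene (C4 and C7 cis).

## Compound list
1 | 2,2-dimethoxyacetaldehyde | COC(OC)C=O | starting material
2 | vinylmagnesium bromide | C=C[Mg]Br | starting material
3 | rac-1,1-dimethoxybut-3-en-2-ol | C=CC(O)C(OC)OC | intermediate
4 | (R)-1,1-dimethoxybut-3-en-2-yl acetate (C8 acetal, C9 acetate, C10 vinyl) | C=C[C@@H](OC(C)=O)C(OC)OC | intermediate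
5 | secondary ozonide of 4, (S)-2,2-dimethoxy-1-(1,2,4-trioxolan-3-yl)ethyl acetate | CC(=O)O[C@H](C1OCOO1)C(OC)OC | intermediate
6 | (R)-1,1-dimethoxy-3-oxopropan-2-yl acetate | O=C[C@@H](OC(C)=O)C(OC)OC | intermediate
7 | 3-chlorobutan-2-one | CC(Cl)C(C)=O | starting material
8 | triphenylphosphine | c1ccc(cc1)P(c1ccccc1)c1ccccc1 | starting material
9 | (3-oxobutan-2-yl)triphenylphosphonium chloride | CC(C(C)=O)[P+](c1ccccc1)(c1ccccc1)c1ccccc1.[Cl-] | intermediate
10 | 3-(triphenyl-λ5-phosphanylidene)butan-2-one | CC(=O)C(C)=P(c1ccccc1)(c1ccccc1)c1ccccc1 | intermediate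
11 | 3-bromo-2-methylprop-1-ene | C=C(C)CBr | starting material
12 | 1-lithio-3-(triphenyl-λ5-phosphanylidene)butan-2-one | [Li]CC(=O)C(C)=P(c1ccccc1)(c1ccccc1)c1ccccc1 | intermediate
13 | 6-methyl-2-(triphenyl-λ5-phosphanylidene)hept-6-en-3-one | C=C(C)CCC(=O)C(C)=P(c1ccccc1)(c1ccccc1)c1ccccc1 | intermediate
14 | (2R,3E)-1,1-dimethoxy-4,8-dimethyl-5-oxonona-3,8-dien-2-yl acetate (C2 ketone, E C1=C10, 9R) | C=C(C)CCC(=O)/C(C)=C/[C@@H](OC(C)=O)C(OC)OC | intermediate
15 | butan-2-one | CCC(C)=O | starting material
16 | N,N-dimethylformamide dimethyl acetal | COC(OC)N(C)C | starting material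
17 | (E)-1-(dimethylamino)pent-1-en-3-one | CCC(=O)/C=C/N(C)C | intermediate
18 | potassium (1E,3Z)-1-(dimethylamino)penta-1,3-dien-3-olate | C/C=C([O-])/C=C/N(C)C.[K+] | intermediate
19 | (1E,3Z)-3-(tert-butyldimethylsilyloxy)-N,N-dimethylpenta-1,3-dien-1-amine | C/C=C(O[Si](C)(C)C(C)(C)C)/C=C/N(C)C | intermediate
20 | Diels–Alder adduct: cyclohexene with C1 (β-Me, α-4-methylpent-4-enoyl), C10 (α-H, β-(R)-1-acetoxy-2,2-dimethoxyethyl), C11 α-Me, C12(OTBS)=C13, C14 α-NMe2 | C=C(C)CCC(=O)[C@@]1(C)[C@@H](N(C)C)C=C(O[Si](C)(C)C(C)(C)C)[C@@H](C)[C@@H]1[C@@H](OC(C)=O)C(OC)OC | intermediate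
21 | 2R alcohol from 20 | C=C(C)CC[C@@H](O)[C@@]1(C)[C@@H](N(C)C)C=C(O[Si](C)(C)C(C)(C)C)[C@@H](C)[C@@H]1[C@@H](OC(C)=O)C(OC)OC | intermediate
22 | 2R propanoate of 21 | C=C(C)CC[C@@H](OC(=O)CC)[C@@]1(C)[C@@H](N(C)C)C=C(O[Si](C)(C)C(C)(C)C)[C@@H](C)[C@@H]1[C@@H](OC(C)=O)C(OC)OC | intermediate
23 | enone aldehyde: ring A cyclohex-2-enone (C12=O, C13=C14, C11 α-Me), 2R propanoate chain on C1, (R)-1-acetoxy-2-oxoethyl on C10 | C=C(C)CC[C@@H](OC(=O)CC)[C@@]1(C)C=CC(=O)[C@@H](C)[C@@H]1[C@@H](OC(C)=O)C=O | intermediate
24 | acrolein | C=CC=O | starting material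
25 | 2-bromopropanoyl bromide (racemic) | CC(Br)C(=O)Br | starting material
26 | 3-bromoprop-1-enyl 2-bromopropanoate (E/Z mixture, racemic at CHBr) | CC(Br)C(=O)OC=CCBr | intermediate
27 | [3-(2-bromopropanoyloxy)allyl]indium dibromide | CC(Br)C(=O)OC=CC[In](Br)Br | intermediate
28 | C8 carbinol: 23 extended by C8H(OH)–C7H(O-2-bromopropanoyl)–CH=CH2; 7S, 7,8-anti, 8,9-anti; both CHBr epimers | C=C(C)CC[C@@H](OC(=O)CC)[C@@]1(C)C=CC(=O)[C@@H](C)[C@@H]1[C@@H](OC(C)=O)[C@@H](O)[C@@H](OC(=O)C(C)Br)C=C | intermediate
29 | C8 ketone from 28 (7S,9R; both CHBr epimers) | C=C(C)CC[C@@H](OC(=O)CC)[C@@]1(C)C=CC(=O)[C@@H](C)[C@@H]1[C@@H](OC(C)=O)C(=O)[C@@H](OC(=O)C(C)Br)C=C | intermediate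
30 | bromozinc ester enolate of 29 | C=C(C)CC[C@@H](OC(=O)CC)[C@@]1(C)C=CC(=O)[C@@H](C)[C@@H]1[C@@H](OC(C)=O)C(=O)[C@@H](OC(O[Zn]Br)=CC)C=C | intermediate
31 | lactone diene: β-hydroxy-α-methyl-γ-vinyl-γ-butyrolactone (7S,8S,17R) on C9, ring A still 11-deoxy | C=C(C)CC[C@@H](OC(=O)CC)[C@@]1(C)C=CC(=O)[C@@H](C)[C@@H]1[C@@H](OC(C)=O)[C@]1(O)[C@@H](C)C(=O)O[C@H]1C=C | intermediate
32 | dilithium salt of 31 (C8 alkoxide, C11=C12 dienolate) | C=C(C)CC[C@@H](OC(=O)CC)[C@@]1(C)C=CC(O[Li])=C(C)[C@@H]1[C@@H](OC(C)=O)[C@]1(O[Li])[C@@H](C)C(=O)O[C@H]1C=C | intermediate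
33 | seco diene: 31 with 11S tertiary OH (α-OH, β-Me) | C=C(C)CC[C@@H](OC(=O)CC)[C@@]1(C)C=CC(=O)[C@@](C)(O)[C@@H]1[C@@H](OC(C)=O)[C@]1(O)[C@@H](C)C(=O)O[C@H]1C=C | intermediate
34 | CNP0240018.1, (1S,2R,5Z,7S,8S,9R,10S,11S,17R)-9-acetoxy-8,11-dihydroxy-12-oxo-2-propanoyloxybriara-5,13-diene 7,19-lactone | CCC(=O)O[C@@H]1CC/C(C)=C\[C@@H]2OC(=O)[C@H](C)[C@@]2(O)[C@H](OC(C)=O)[C@@H]2[C@]1(C)C=CC(=O)[C@@]2(C)O | target

## Step count and risks
Total step count: 18.
Longest linear sequence: 13 (steps 1, 2, 3, 6, 9, 10, 11, 12, 14, 15, 16, 17, 18).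

**Step 9, Diels–Alder on a trisubstituted, γ-branched enone.** Both reactivity and facial selectivity are at risk. If the aminodiene 19 decomposes before it adds, set out from 14. Use the smaller and thermally robust (Z)-3-(tert-butyldimethylsilyloxy)penta-1,3-diene F1 (from pent-1-en-3-one, TBSOTf, Et3N) under 1.0 GPa in CH2Cl2, which gives the silyl enol ether cycloadduct F2. CBS reduction as in step 10 gives the C2 alcohol F3, and propanoic anhydride with DMAP gives the C2 propanoate F4. Saegusa–Ito dehydrogenation with Pd(OAc)2 in MeCN then creates the C13=C14 double bond and gives the enone acetal F5. Aqueous TFA unmasks the aldehyde and the sequence comes back to the route at 23.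

**Step 14, key coupling.** The risks are acyl migration in the indium alkoxide, attack of indium on the bromo ester, and weak control at C7.

**Step 18, ten-membered ring closure to a trisubstituted alkene next to the rigid lactone.** If 33 only oligomerises, set out from 29 and close the ring first. At that stage C8 is still a flat ketone and the chain is more flexible. Second-generation Grubbs catalyst at 0.5 mM gives the macrocyclic keto bromo ester F6. Zinc dust in THF performs the Reformatsky closure inside the ring to give the 11-deoxy macrocycle F7. The conditions of step 17 then hydroxylate C11 and come back to the route at 34.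

Further compounds
F1 | step 9 | (Z)-3-(tert-butyldimethylsilyloxy)penta-1,3-diene | C/C=C(O[Si](C)(C)C(C)(C)C)/C=C
F2 | step 9 | silyl enol ether cycloadduct | C=C(C)CCC(=O)[C@@]1(C)CC=C(O[Si](C)(C)C(C)(C)C)[C@@H](C)[C@@H]1[C@@H](OC(C)=O)C(OC)OC
F3 | step 9 | C2 alcohol | C=C(C)CC[C@@H](O)[C@@]1(C)CC=C(O[Si](C)(C)C(C)(C)C)[C@@H](C)[C@@H]1[C@@H](OC(C)=O)C(OC)OC
F4 | step 9 | C2 propanoate | C=C(C)CC[C@@H](OC(=O)CC)[C@@]1(C)CC=C(O[Si](C)(C)C(C)(C)C)[C@@H](C)[C@@H]1[C@@H](OC(C)=O)C(OC)OC
F5 | step 9 | enone acetal | C=C(C)CC[C@@H](OC(=O)CC)[C@@]1(C)C=CC(=O)[C@@H](C)[C@@H]1[C@@H](OC(C)=O)C(OC)OC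
F6 | step 18 | macrocyclic keto bromo ester | CCC(=O)O[C@@H]1CC/C(C)=C\[C@H](OC(=O)C(C)Br)C(=O)[C@H](OC(C)=O)[C@@H]2[C@]1(C)C=CC(=O)[C@H]2C
F7 | step 18 | 11-deoxy macrocycle | CCC(=O)O[C@@H]1CC/C(C)=C\[C@@H]2OC(=O)[C@H](C)[C@@]2(O)[C@H](OC(C)=O)[C@@H]2[C@]1(C)C=CC(=O)[C@H]2C
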